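The runs stem from a simulated flask with constants of no real substance; scatter was added.

A small charge runs a slower clock. This flask holds 0.25 M of starting material, less than maple or birch, with the same equivalents of reagent as those runs.

| setting | maple | birch | oak | flask |
|---|---|---|---|---|
| starting material | 0.35 M | 0.55 M | 0.25 M | 0.25 M |
| reagent | 2 equiv | 2 equiv | 4 equiv | 2.00 equiv |
| capture agent | 0.0125 M | 0.0125 M | 0.0125 M | 0.0125 M |
| remark | run made earlier | run made earlier | run made earlier |  |
| time |  |  |  | 3.0 d |

- maple (time / h: bis adduct / %, triple product / %): 10.0: 16.0, 6.5; 20.0: 14.4, 5.6; 30.0: 15.5, 6.1; 40.0: 14.2, 7.2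
- birch (time / h: bis adduct / %, triple product / %): 3.00: 11.4, 6.7; 8.00: 15.4, 6.6; 20.0: 13.0, 6.2; 40.0: 14.5, 6.6
- oak (time / h: bis adduct / %, triple product / %): 5.00: 15.5, 5.5; 15.0: 8.3, 3.5; 30.0: 5.9, 2.7; 40.0: 2.1, 1.3

(scatter of a reading: 1 percentage point)

- the earlier runs were read with a standard deviation of 1 percentage point

* equivalents of reagent to starting material, everything else as given, that leave most bis adduct at 3.0 d
* the amount of bis adduct then, in percent of the starting material charged
* the amount of bis adduct with the amounts as given

Maple and birch read flat at much the same height although their charges differ, so dilution seems to change when a flask arrives, not where. Two times then matter: the time this flask needs and the time it is given. If each step is a meeting of two molecules, then at equal equivalents the curves, as fractions of the charge, stretch in time inversely with the reagent charged. That puts a mean reagent level, the same fraction of the charge in both flasks, in place of a falling curve. Maple was already flat at its first reading, 10.0 h, so I stretch that reading by the ratio of reagent charged and get the settling time 14.0 h. The stretching errs on the capture agent, which stays at 0.0125 M and so is 5.00 % of this flask's charge against 3.57 % in maple. The time given is longer than the settling time by a factor 5.14, so I expect this flask to stand on the plateau of those runs.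

The forecast gave 14.6 % as it stands, and 15.5 % at 2.05 equiv, holding that “three days should be ample to reach the plateau”.

The flask gives 14.1 % of bis adduct, and at best 14.3 % at 1.84 equiv.

    starting material + reagent → first product + by-product (k = 2.30 × 10⁻⁴ /M/s)
    reagent + first product → bis adduct + by-product (k = 8.30 × 10⁻⁵ /M/s)
    reagent + bis adduct → triple product + by-product (k = 2.70 × 10⁻⁴ /M/s)
    reagent + triple product → tetra adduct + by-product (k = 4.10 × 10⁻⁴ /M/s)
    reagent + triple product → over-reaction product (k = 2.40 × 10⁻⁴ /M/s)
    first product + capture agent → trapped intermediate (k = 0.00150 /M/s)

Against the settling time of 14.0 h, this flask's reagent was down to 1.18 % of its charge at 1.50 d, with bis adduct already at 14.2 %. Birch has the same equivalents as this flask, so the same rule applies and shrinks the settling time to 6.36 h, later than birch's first reading and earlier than its second. Birch read 11.4 % of bis adduct at 3.00 h and 15.4 % at 8.00 h.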